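Both indoles carry hydrogen at C2 and the hexasubstituted central benzene ring at C3. Each N1–C2 bond is therefore cut back to an ortho-nitroaryl group on the internal carbon of a 1,1-diarylethene whose CH2 terminus becomes C2. One palladium-catalysed, CO-driven reductive cyclisation then forms both N1–C2 bonds and closes both pyrrole rings at once, giving the target without protecting groups. The precursor is 2,3,5,6-tetramethoxybenzene bearing, para to one another, a 1-(2-nitrophenyl)vinyl and a 1-(2-nitro-5-prenylphenyl)vinyl group. It is assembled from a 1,4-diacetyl arene by two successive Barluenga couplings and a late Stille prenylation of an aryl chloride.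

Key step: step 8

Remark on the chemistry: the target is achiral and has no stereogenic double bond. The C=N geometry of the two tosylhydrazones is left undefined because both isomers give the same diazo compound, and the non-isolated hemiaminal adduct of the acylation step is a diastereomer mixture whose stereocentres vanish on work-up.

Step 1
Reactants: 1 1,2,4,5-tetramethoxybenzene
Product: 2 1,4-dibromo-2,3,5,6-tetramethoxybenzene
Conditions: Br2 (2.2 equiv), CH2Cl2, 0 °C to rt
Reagents that add atoms: bromine, BrBr
Why: Electrophilic aromatic bromination: the two unsubstituted positions of 1 are para to each other, each activated by two ortho methoxy groups, and are the only sites open, so twofold bromination should give 2 with no regiochemical choice.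

Step 2
Reactants: 2 1,4-dibromo-2,3,5,6-tetramethoxybenzene; 3 N-methoxy-N-methylacetamide
Product: 6 1,1'-(2,3,5,6-tetramethoxy-1,4-phenylene)di(ethan-1-one), via dilithio arene 4 (not isolated), via bis-hemiaminal dilithium alkoxide 5 (not isolated)
Conditions: t-BuLi (4.4 equiv), THF, −78 °C; then 3 (3 equiv), −78 °C to 0 °C; then 1 M HCl
Reagents that add atoms: none
Why: Twofold bromine–lithium exchange followed by Weinreb ketone synthesis: excess t-BuLi makes the exchange irreversible and gives an aryl dilithium stabilised by its flanking methoxy groups, and each acylation should stop at the chelated tetrahedral adduct, so the two ketones appear only on acidic work-up and cannot be attacked a second time.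

Step 3
Reactants: 6 1,1'-(2,3,5,6-tetramethoxy-1,4-phenylene)di(ethan-1-one)
Product: 7 N'-[1-(4-acetyl-2,3,5,6-tetramethoxyphenyl)ethylidene]-4-methylbenzenesulfonohydrazide
Conditions: TsNHNH2 (0.6 equiv relative to 6), TsOH·H2O (cat.), MeOH, 65 °C
Reagents that add atoms: 4-methylbenzenesulfonohydrazide, Cc1ccc(cc1)S(=O)(=O)NN
Why: Acid-catalysed condensation of a ketone with a sulfonyl hydrazide (tosylhydrazone formation): the two acetyl groups are twisted out of conjugation and react independently, so a deficit of the hydrazide should give mainly the mono-hydrazone 7, which is separated by crystallisation or chromatography from surplus 6 (recycled) and from a little bis-hydrazone.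

Step 4
Reactants: 7 N'-[1-(4-acetyl-2,3,5,6-tetramethoxyphenyl)ethylidene]-4-methylbenzenesulfonohydrazide; 8 1-bromo-2-nitrobenzene
Product: 9 1-{2,3,5,6-tetramethoxy-4-[1-(2-nitrophenyl)ethenyl]phenyl}ethan-1-one
Conditions: PdCl2(PPh3)2 (5 mol %), LiOt-Bu (2.5 equiv), 1,4-dioxane, 100 °C
Reagents that add atoms: none
Why: Barluenga cross-coupling: LiOt-Bu converts the hydrazone into a diazo compound, the arylpalladium bromide formed by fast oxidative addition of zerovalent palladium to the nitro-activated C–Br bond of 8 traps it as a palladium carbene, and aryl migration followed by beta-hydride elimination from the methyl group should give the 1,1-diarylethene, while the hindered acetyl group is expected to stay a spectator under a PPh3-ligated catalyst that is poor at enolate arylation.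

Step 5
Reactants: 9 1-{2,3,5,6-tetramethoxy-4-[1-(2-nitrophenyl)ethenyl]phenyl}ethan-1-one
Product: 10 4-methyl-N'-(1-{2,3,5,6-tetramethoxy-4-[1-(2-nitrophenyl)ethenyl]phenyl}ethylidene)benzenesulfonohydrazide
Conditions: TsNHNH2 (1.5 equiv), TsOH·H2O (cat.), MeOH, 65 °C
Reagents that add atoms: 4-methylbenzenesulfonohydrazide, Cc1ccc(cc1)S(=O)(=O)NN
Why: Tosylhydrazone formation by acid-catalysed condensation, now with the hydrazide in excess since only one ketone remains; the nitro group, the hindered 1,1-diarylethene and the methyl ethers should be inert to warm methanol containing a trace of sulfonic acid.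

Step 6
Reactants: 10 4-methyl-N'-(1-{2,3,5,6-tetramethoxy-4-[1-(2-nitrophenyl)ethenyl]phenyl}ethylidene)benzenesulfonohydrazide; 11 2-bromo-4-chloro-1-nitrobenzene
Product: 12 1-[1-(5-chloro-2-nitrophenyl)ethenyl]-2,3,5,6-tetramethoxy-4-[1-(2-nitrophenyl)ethenyl]benzene
Conditions: PdCl2(PPh3)2 (5 mol %), LiOt-Bu (2.5 equiv), 1,4-dioxane, 100 °C
Reagents that add atoms: none
Why: Second Barluenga cross-coupling by the same sequence of diazo formation, palladium carbene formation, migratory insertion and beta-hydride elimination; with PPh3 as ligand, oxidative addition should take place at the C–Br bond ortho to the nitro group of 11 and leave the C–Cl bond para to it for the next step.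

Step 7
Reactants: 12 1-[1-(5-chloro-2-nitrophenyl)ethenyl]-2,3,5,6-tetramethoxy-4-[1-(2-nitrophenyl)ethenyl]benzene; 13 tributyl(3-methylbut-2-en-1-yl)stannane
Product: 14 1,2,4,5-tetramethoxy-3-{1-[5-(3-methylbut-2-en-1-yl)-2-nitrophenyl]ethenyl}-6-[1-(2-nitrophenyl)ethenyl]benzene
Conditions: Pd2(dba)3 (3 mol %; dba = dibenzylideneacetone), P(t-Bu)3 (12 mol %), CsF (2.2 equiv), 1,4-dioxane, 100 °C
Reagents that add atoms: none
Why: Migita–Kosugi–Stille coupling of an aryl chloride: the C–Cl bond para to a nitro group is activated for oxidative addition to zerovalent palladium carrying the bulky, electron-rich P(t-Bu)3, fluoride activates the stannane, and reductive elimination through the less hindered primary terminus of the allyl group should give the linear prenyl arene, the nitro groups and the hindered 1,1-diarylethenes taking no part.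

Step 8
Reactants: 14 1,2,4,5-tetramethoxy-3-{1-[5-(3-methylbut-2-en-1-yl)-2-nitrophenyl]ethenyl}-6-[1-(2-nitrophenyl)ethenyl]benzene
Product: 15 3-[4-(1H-indol-3-yl)-2,3,5,6-tetramethoxyphenyl]-5-(3-methylbut-2-en-1-yl)-1H-indole
Conditions: Pd(OAc)2 (10 mol %), 1,10-phenanthroline (20 mol %), CO (6 atm), DMF, 120 °C
Reagents that add atoms: none
Why: Zerovalent palladium, formed from Pd(OAc)2 under CO and held by phenanthroline, strips oxygen from each nitro group with CO (leaving as CO2) to give a nitrosoarene or palladium-bound nitrene equivalent, which attacks the neighbouring alkene at its CH2 terminus; a hydrogen shift and a further CO deoxygenation of the N-hydroxyindole-level intermediate should then deliver the aromatic NH pyrrole. The closest known reaction type is the palladium-catalysed, CO-driven reductive N-heterocyclisation of 2-nitrostyrenes, the catalytic counterpart of the Cadogan–Sundberg indole synthesis. Each of the two pyrrole rings closes in a five-membered endo mode (formally 5-endo-trig, equivalent to a six-electron, five-atom electrocyclisation of the ortho-nitrosostyrene), forming N1–C2 while C3 already carries the central ring. No stereocentre is created. The step needs nitrogen to bond only to the vinylic CH2 and to leave the prenyl alkene alone: the alkene carbon bearing both aryl groups is fully substituted, so only the 3-arylindole can aromatise, the prenyl group sits para to nitrogen on its ring and cannot be reached, and the neutral, non-acidic medium should spare the trisubstituted alkene and the four methyl ethers.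

Compound list
1 | 1,2,4,5-tetramethoxybenzene | COc1cc(OC)c(OC)cc1OC | starting material
2 | 1,4-dibromo-2,3,5,6-tetramethoxybenzene | COc1c(Br)c(OC)c(OC)c(Br)c1OC | intermediate
3 | N-methoxy-N-methylacetamide | CC(=O)N(C)OC | starting material
4 | 1,4-dilithio-2,3,5,6-tetramethoxybenzene (not isolated) | [Li]c1c(OC)c(OC)c([Li])c(OC)c1OC | intermediate
5 | dilithium 1,1'-(2,3,5,6-tetramethoxy-1,4-phenylene)bis{1-[methoxy(methyl)amino]ethan-1-olate} (not isolated; diastereomer mixture) | COc1c(OC)c(C(C)(O[Li])N(C)OC)c(OC)c(OC)c1C(C)(O[Li])N(C)OC | intermediate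
6 | 1,1'-(2,3,5,6-tetramethoxy-1,4-phenylene)di(ethan-1-one) | COc1c(OC)c(C(C)=O)c(OC)c(OC)c1C(C)=O | intermediate
7 | N'-[1-(4-acetyl-2,3,5,6-tetramethoxyphenyl)ethylidene]-4-methylbenzenesulfonohydrazide (C=N geometry undefined) | COc1c(OC)c(C(C)=NNS(=O)(=O)c2ccc(C)cc2)c(OC)c(OC)c1C(C)=O | intermediate
8 | 1-bromo-2-nitrobenzene | O=[N+]([O-])c1ccccc1Br | starting material
9 | 1-{2,3,5,6-tetramethoxy-4-[1-(2-nitrophenyl)ethenyl]phenyl}ethan-1-one | COc1c(OC)c(C(C)=O)c(OC)c(OC)c1C(=C)c1ccccc1[N+](=O)[O-] | intermediate
10 | 4-methyl-N'-(1-{2,3,5,6-tetramethoxy-4-[1-(2-nitrophenyl)ethenyl]phenyl}ethylidene)benzenesulfonohydrazide (C=N geometry undefined) | COc1c(OC)c(C(C)=NNS(=O)(=O)c2ccc(C)cc2)c(OC)c(OC)c1C(=C)c1ccccc1[N+](=O)[O-] | intermediate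
11 | 2-bromo-4-chloro-1-nitrobenzene | O=[N+]([O-])c1ccc(Cl)cc1Br | starting material
12 | 1-[1-(5-chloro-2-nitrophenyl)ethenyl]-2,3,5,6-tetramethoxy-4-[1-(2-nitrophenyl)ethenyl]benzene | COc1c(OC)c(C(=C)c2cc(Cl)ccc2[N+](=O)[O-])c(OC)c(OC)c1C(=C)c1ccccc1[N+](=O)[O-] | intermediate
13 | tributyl(3-methylbut-2-en-1-yl)stannane | CCCC[Sn](CCCC)(CCCC)CC=C(C)C | starting material
14 | 1,2,4,5-tetramethoxy-3-{1-[5-(3-methylbut-2-en-1-yl)-2-nitrophenyl]ethenyl}-6-[1-(2-nitrophenyl)ethenyl]benzene | COc1c(OC)c(C(=C)c2cc(CC=C(C)C)ccc2[N+](=O)[O-])c(OC)c(OC)c1C(=C)c1ccccc1[N+](=O)[O-] | intermediate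
15 | 3-[4-(1H-indol-3-yl)-2,3,5,6-tetramethoxyphenyl]-5-(3-methylbut-2-en-1-yl)-1H-indole | COc1c(OC)c(-c2c[nH]c3ccc(CC=C(C)C)cc23)c(OC)c(OC)c1-c1c[nH]c2ccccc12 | target

Total step count: 8. Longest linear sequence: 8 steps (1 to 15); the fragments 3, 8, 11 and 13 are used as purchased.

Steps most likely to fail

Step 8. Each reacting centre is flanked by the fully ortho-substituted central ring, so one nitro group may cyclise while the other stalls at the nitroso or N-hydroxyindole level. Reduction to the aniline may also overtake ring closure. The fallback sets out from 14 and comes back at 15. It replaces the catalytic CO reduction by a Cadogan–Sundberg deoxygenation with stoichiometric trivalent phosphorus: PPh3 in excess with catalytic MoO2Cl2(dmf)2 in refluxing toluene. This transfers the nitro oxygen atoms to phosphorus and should close the same two N1–C2 bonds without CO pressure or palladium. No new isolable compound is made.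

Step 4. The lithium enolate of the free acetyl group may be arylated by 8, either through palladium or by nucleophilic aromatic substitution. Carbene insertion at the di-ortho-substituted centre may also be slow enough for the diazo compound to decompose. The fallback sets out from 2 and comes back at 9, and keeps the second acetyl group masked as a bromide until after the coupling.
- Single bromine–lithium exchange of 2 (n-BuLi, 1.05 equiv, THF, −78 °C) should give (4-bromo-2,3,5,6-tetramethoxyphenyl)lithium F1.
- Addition of F1 to 3 gives lithium 1-(4-bromo-2,3,5,6-tetramethoxyphenyl)-1-[methoxy(methyl)amino]ethan-1-olate F2, and 1 M HCl releases 1-(4-bromo-2,3,5,6-tetramethoxyphenyl)ethan-1-one F3.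
- Condensation with TsNHNH2 gives N'-[1-(4-bromo-2,3,5,6-tetramethoxyphenyl)ethylidene]-4-methylbenzenesulfonohydrazide F4.
- Barluenga coupling of F4 with 8 under the conditions of step 4 should engage only the nitro-activated bromide and leave the hindered, electron-rich one, giving 1-bromo-2,3,5,6-tetramethoxy-4-[1-(2-nitrophenyl)ethenyl]benzene F5.
- Stille coupling of F5 with tributyl(1-ethoxyethenyl)stannane (Pd2(dba)3, P(t-Bu)3, CsF, dioxane, 100 °C) gives 1-(1-ethoxyethenyl)-2,3,5,6-tetramethoxy-4-[1-(2-nitrophenyl)ethenyl]benzene F6.
- Dilute aqueous HCl in THF hydrolyses the enol ether F6 to 9.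

Step 7. Allylic transposition during transmetalation or reductive elimination may give the 1,1-dimethylallyl isomer, and oxidative addition to the C–Cl bond may be slow enough for the stannane to be consumed by homocoupling. The fallback sets out from 12 and comes back at 14, and builds the prenyl group in two stages so that no unsymmetrical allyl group is transferred.
- Stille coupling of 12 with allyltributylstannane under the conditions of step 7 gives 1-[1-(2-nitro-5-(prop-2-en-1-yl)phenyl)ethenyl]-2,3,5,6-tetramethoxy-4-[1-(2-nitrophenyl)ethenyl]benzene F7; the symmetrical allyl group removes the regiochemical question.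
- Olefin cross-metathesis of F7 with excess 2-methylbut-2-ene (second-generation Grubbs catalyst, CH2Cl2, 40 °C) converts the terminal alkene into the prenyl group of 14. The two 1,1-diarylethenes are too hindered to enter metathesis.

Further compounds
F0 | step 8 | none | none
F1 | step 4 | (4-bromo-2,3,5,6-tetramethoxyphenyl)lithium | [Li]c1c(OC)c(OC)c(Br)c(OC)c1OC
F2 | step 4 | lithium 1-(4-bromo-2,3,5,6-tetramethoxyphenyl)-1-[methoxy(methyl)amino]ethan-1-olate (racemic) | COc1c(OC)c(C(C)(O[Li])N(C)OC)c(OC)c(OC)c1Br
F3 | step 4 | 1-(4-bromo-2,3,5,6-tetramethoxyphenyl)ethan-1-one | COc1c(OC)c(C(C)=O)c(OC)c(OC)c1Br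
F4 | step 4 | N'-[1-(4-bromo-2,3,5,6-tetramethoxyphenyl)ethylidene]-4-methylbenzenesulfonohydrazide (C=N geometry undefined) | COc1c(OC)c(C(C)=NNS(=O)(=O)c2ccc(C)cc2)c(OC)c(OC)c1Br
F5 | step 4 | 1-bromo-2,3,5,6-tetramethoxy-4-[1-(2-nitrophenyl)ethenyl]benzene | COc1c(OC)c(Br)c(OC)c(OC)c1C(=C)c1ccccc1[N+](=O)[O-]
F6 | step 4 | 1-(1-ethoxyethenyl)-2,3,5,6-tetramethoxy-4-[1-(2-nitrophenyl)ethenyl]benzene | CCOC(=C)c1c(OC)c(OC)c(C(=C)c2ccccc2[N+](=O)[O-])c(OC)c1OC
F7 | step 7 | 1-[1-(2-nitro-5-(prop-2-en-1-yl)phenyl)ethenyl]-2,3,5,6-tetramethoxy-4-[1-(2-nitrophenyl)ethenyl]benzene | COc1c(OC)c(C(=C)c2cc(CC=C)ccc2[N+](=O)[O-])c(OC)c(OC)c1C(=C)c1ccccc1[N+](=O)[O-]
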